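Assumption: compounds 1, 3, 4, 9, 15 and 17 are bought (1 as the racemate); ring atoms are labelled C2–C6 and side-chain atoms C1′–C10′ as in the target.

## Retrosynthetic overview

1. Target 20 ⇐ alkynyl lactone 19 by syn semi-hydrogenation of the C1′≡C2′ alkyne (Z-alkene made last).
2. 19 ⇐ enynal 16 + phosphonoacetic acid 17: the C6–O1 bond is made by a catalyst-controlled oxa-Michael addition that sets C6, and the dihydropyranone is closed in the same flask by intramolecular HWE olefination.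
3. 16 ⇐ ynal 14 (Wittig) ⇐ acetal 13; the C6′ carbinol comes from 1,3-syn reduction of ketone 11.
4. 11 ⇐ alkyne 9 + epoxide 8 (C2′–C3′ bond); 8 ⇐ dithiane 3 as C6′ linchpin joining (R)-epoxide 2 (C8′–O from hydrolytic kinetic resolution of 1) and (S)-epichlorohydrin 4 (C4′–O).
5. Ring order: the oxirane of 8 (step 2, opened in step 3), then the dihydropyranone (step 8), the only ring of the target.

## Route

Step 1
Reactants: 1 rac-2-(2-phenylethyl)oxirane
Product: 2 (2R)-2-(2-phenylethyl)oxirane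
Conditions: (R,R)-(salen)Co(OAc) (0.5 mol %; trivalent cobalt; salen = N,N′-bis(3,5-di-tert-butylsalicylidene)cyclohexane-1,2-diamine dianion), H2O (0.55 equiv), THF, 0 °C → rt
Reagents that add atoms: none
Why: Jacobsen hydrolytic kinetic resolution: the chiral cobalt complex hydrates the (S)-epoxide much faster (C–O bond formation at the CH2 terminus), leaving (R)-2, whose stereocentre becomes C8′.

Step 2
Reactants: 2 (2R)-2-(2-phenylethyl)oxirane; 3 2-[tert-butyl(dimethyl)silyl]-1,3-dithiane; 4 (S)-epichlorohydrin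
Product: 8 tert-butyl(dimethyl){[(2R)-1-(2-{[(2S)-oxiran-2-yl]methyl}-1,3-dithian-2-yl)-4-phenylbutan-2-yl]oxy}silane, via lithium alkoxide 5 (not isolated), via lithiated dithiane 6 (not isolated), via chlorohydrin alkoxide 7 (not isolated)
Conditions: 3, t-BuLi, Et2O, −78 → −45 °C; 2, −78 → −25 °C; then 4 (2 equiv), HMPA/THF, −78 °C → rt
Reagents that add atoms: 2-[tert-butyl(dimethyl)silyl]-1,3-dithiane CC(C)(C)[Si](C)(C)C1SCCCS1; (S)-epichlorohydrin ClC[C@@H]1CO1
Why: Anion relay (dithiane linchpin) coupling: lithiated 3 opens 2 at its CH2 end, HMPA triggers the 1,4-Brook rearrangement that silylates O8′ and returns the carbanion to the dithiane carbon, which opens 4 at the epoxide CH2; the alkoxide then displaces chloride (Williamson closure), so C8′ and C4′ keep the configurations of 2 and 4.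

Step 3
Reactants: 8 epoxide; 9 3,3-diethoxyprop-1-yne
Product: 10 (2R)-1-{2-[(2R)-2-{[tert-butyl(dimethyl)silyl]oxy}-4-phenylbutyl]-1,3-dithian-2-yl}-6,6-diethoxyhex-4-yn-2-ol
Conditions: 9 (2 equiv), n-BuLi, THF, −78 °C; BF3·OEt2; then 8, −78 °C
Reagents that add atoms: 3,3-diethoxyprop-1-yne C#CC(OCC)OCC
Why: Yamaguchi-type BF3-mediated alkynylation: the lithium acetylide opens the activated terminal epoxide at its unsubstituted carbon, so C4′ is untouched and emerges as the free (R)-carbinol.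

Step 4
Reactants: 10 hydroxy dithiane
Product: 11 (5R,9R)-9-{[tert-butyl(dimethyl)silyl]oxy}-1,1-diethoxy-5-hydroxy-11-phenylundec-2-yn-7-one
Conditions: MeI, CaCO3, MeCN/H2O (9:1), 40 °C
Reagents that add atoms: water O
Why: Alkylative dithiane hydrolysis (S-methylation, then hydrolysis) under CaCO3 buffering unveils the C6′ ketone without touching the acetal, the silyl ether or the alkyne.

Step 5
Reactants: 11 β-hydroxy ketone
Product: 13 (5R,7R,9R)-9-{[tert-butyl(dimethyl)silyl]oxy}-1,1-diethoxy-11-phenylundec-2-yne-5,7-diol, via diethylborinate 12 (not isolated)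
Conditions: Et2BOMe, THF/MeOH (4:1), −78 °C; NaBH4; then MeOH co-evaporation
Reagents that add atoms: none
Why: Narasaka–Prasad reduction: the diethylboron chelate of the β-hydroxy ketone is attacked axially by external hydride, giving the 4′,6′-syn diol, which is 6′,8′-anti as the target requires (the new centre is labelled 7R only because O9 carries silicon; it is the 6′S arrangement of the target).

Step 6
Reactants: 13 silyl ether acetal
Product: 14 (5R,7S,9R)-5,7,9-trihydroxy-11-phenylundec-2-ynal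
Conditions: TFA/H2O/THF, 0 °C → rt
Reagents that add atoms: water O
Why: Acid hydrolysis cleaves the silyl ether and the diethyl acetal in one operation; trifluoroacetate is too poor a nucleophile to add to the ynal.

Step 7
Reactants: 14 ynal; 15 (triphenylphosphoranylidene)acetaldehyde
Product: 16 (2E,7R,9S,11R)-7,9,11-trihydroxy-13-phenyltridec-2-en-4-ynal
Conditions: 15 (1.1 equiv), CH2Cl2, rt
Reagents that add atoms: (triphenylphosphoranylidene)acetaldehyde O=CC=P(c1ccccc1)(c1ccccc1)c1ccccc1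
Why: Wittig olefination with the stabilised formyl ylide is E-selective and tolerates free hydroxyls; the ynal is far more electrophilic than the product enal, so the reaction stops after one homologation.

Step 8
Reactants: 16 enynal; 17 (diethoxyphosphoryl)acetic acid
Product: 19 (6S)-6-[(4R,6S,8R)-4,6,8-trihydroxy-10-phenyldec-1-yn-1-yl]-5,6-dihydro-2H-pyran-2-one, via phosphonoacetate aldehyde 18 (not isolated)
Conditions: (S)-2-{bis[3,5-bis(trifluoromethyl)phenyl][(trimethylsilyl)oxy]methyl}pyrrolidine (20 mol %), 17 (2 equiv), i-Pr2NEt (1 equiv), LiCl (3 equiv), CHCl3/MeCN, 0 °C → rt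
Reagents that add atoms: (diethoxyphosphoryl)acetic acid OC(=O)CP(=O)(OCC)OCC
Why: Proposed new method: aminocatalytic oxa-Michael/intramolecular Horner–Wadsworth–Emmons lactone annulation — the (S)-prolinol silyl ether converts 16 into an E-iminium ion whose Re face at C6 is shielded by the diaryl(silyloxy)methyl group, so the carboxylate of half-neutralised 17 adds to the Si face and forms the C6–O1 bond with 6S configuration; enamine hydrolysis gives β-acyloxy aldehyde 18, whose phosphonate (now an ester and acidic enough for LiCl/i-Pr2NEt, unlike unreacted 17) closes onto C4 by intramolecular HWE, an irreversible step that pulls the reversible, uphill carboxylate addition forward and fixes the ring alkene as cis; the triol cannot compete because the rigid enyne keeps its hydroxyls away from C6; the closest known reaction types are the iminium-catalysed oxa-Michael addition of oximes to enals and the Masamune–Roush intramolecular HWE lactonisation of β-(phosphonoacetoxy) aldehydes.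

Step 9
Reactants: 19 alkynyl lactone
Product: 20 (6S)-6-[(1Z,4R,6S,8R)-4,6,8-trihydroxy-10-phenyldec-1-en-1-yl]-5,6-dihydro-2H-pyran-2-one
Conditions: H2 (1 atm), Pd/CaCO3 poisoned with Pb(OAc)2 (Lindlar catalyst), quinoline, EtOAc, rt
Reagents that add atoms: none
Why: Lindlar semi-hydrogenation adds H2 syn on the poisoned palladium surface to give the Z-alkene; with quinoline the conjugated ring alkene and the allylic C6–O bond are left alone.

## Compound list

1 | rac-2-(2-phenylethyl)oxirane | C1OC1CCc1ccccc1 | starting material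
2 | (2R)-2-(2-phenylethyl)oxirane | C1O[C@@H]1CCc1ccccc1 | intermediate
3 | 2-[tert-butyl(dimethyl)silyl]-1,3-dithiane | CC(C)(C)[Si](C)(C)C1SCCCS1 | starting material
4 | (S)-epichlorohydrin, (2S)-2-(chloromethyl)oxirane | ClC[C@@H]1CO1 | starting material
5 | lithium (2R)-1-{2-[tert-butyl(dimethyl)silyl]-1,3-dithian-2-yl}-4-phenylbutan-2-olate | CC(C)(C)[Si](C)(C)C1(SCCCS1)C[C@H](O[Li])CCc1ccccc1 | intermediate
6 | 2-[(2R)-2-{[tert-butyl(dimethyl)silyl]oxy}-4-phenylbutyl]-2-lithio-1,3-dithiane | [Li]C1(SCCCS1)C[C@H](O[Si](C)(C)C(C)(C)C)CCc1ccccc1 | intermediate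
7 | lithium (2S)-1-chloro-3-{2-[(2R)-2-{[tert-butyl(dimethyl)silyl]oxy}-4-phenylbutyl]-1,3-dithian-2-yl}propan-2-olate | [Li]O[C@H](CCl)CC1(SCCCS1)C[C@H](O[Si](C)(C)C(C)(C)C)CCc1ccccc1 | intermediate
8 | tert-butyl(dimethyl){[(2R)-1-(2-{[(2S)-oxiran-2-yl]methyl}-1,3-dithian-2-yl)-4-phenylbutan-2-yl]oxy}silane | C1O[C@H]1CC1(SCCCS1)C[C@H](O[Si](C)(C)C(C)(C)C)CCc1ccccc1 | intermediate
9 | 3,3-diethoxyprop-1-yne | C#CC(OCC)OCC | starting material
10 | (2R)-1-{2-[(2R)-2-{[tert-butyl(dimethyl)silyl]oxy}-4-phenylbutyl]-1,3-dithian-2-yl}-6,6-diethoxyhex-4-yn-2-ol | CCOC(OCC)C#CC[C@@H](O)CC1(SCCCS1)C[C@H](O[Si](C)(C)C(C)(C)C)CCc1ccccc1 | intermediate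
11 | (5R,9R)-9-{[tert-butyl(dimethyl)silyl]oxy}-1,1-diethoxy-5-hydroxy-11-phenylundec-2-yn-7-one | CCOC(OCC)C#CC[C@@H](O)CC(=O)C[C@H](O[Si](C)(C)C(C)(C)C)CCc1ccccc1 | intermediate
12 | (5R,9R)-9-{[tert-butyl(dimethyl)silyl]oxy}-5-[(diethylboranyl)oxy]-1,1-diethoxy-11-phenylundec-2-yn-7-one | CCOC(OCC)C#CC[C@@H](OB(CC)CC)CC(=O)C[C@H](O[Si](C)(C)C(C)(C)C)CCc1ccccc1 | intermediate
13 | (5R,7R,9R)-9-{[tert-butyl(dimethyl)silyl]oxy}-1,1-diethoxy-11-phenylundec-2-yne-5,7-diol | CCOC(OCC)C#CC[C@@H](O)C[C@@H](O)C[C@H](O[Si](C)(C)C(C)(C)C)CCc1ccccc1 | intermediate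
14 | (5R,7S,9R)-5,7,9-trihydroxy-11-phenylundec-2-ynal | O=CC#CC[C@@H](O)C[C@@H](O)C[C@H](O)CCc1ccccc1 | intermediate
15 | (triphenylphosphoranylidene)acetaldehyde | O=CC=P(c1ccccc1)(c1ccccc1)c1ccccc1 | starting material
16 | (2E,7R,9S,11R)-7,9,11-trihydroxy-13-phenyltridec-2-en-4-ynal | O=C/C=C/C#CC[C@@H](O)C[C@@H](O)C[C@H](O)CCc1ccccc1 | intermediate
17 | (diethoxyphosphoryl)acetic acid | OC(=O)CP(=O)(OCC)OCC | starting material
18 | (3S,7R,9S,11R)-7,9,11-trihydroxy-1-oxo-13-phenyltridec-4-yn-3-yl (diethoxyphosphoryl)acetate | O=CC[C@H](OC(=O)CP(=O)(OCC)OCC)C#CC[C@@H](O)C[C@@H](O)C[C@H](O)CCc1ccccc1 | intermediate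
19 | (6S)-6-[(4R,6S,8R)-4,6,8-trihydroxy-10-phenyldec-1-yn-1-yl]-5,6-dihydro-2H-pyran-2-one | O=C1C=CC[C@@H](C#CC[C@@H](O)C[C@@H](O)C[C@H](O)CCc2ccccc2)O1 | intermediate
20 | (6S)-6-[(1Z,4R,6S,8R)-4,6,8-trihydroxy-10-phenyldec-1-en-1-yl]-5,6-dihydro-2H-pyran-2-one | O=C1C=CC[C@@H](/C=C\C[C@@H](O)C[C@@H](O)C[C@H](O)CCc2ccccc2)O1 | target

## Step count and risks

Total step count: 9. Longest linear sequence: 9 (1 → 20; all other inputs are bought).

**Step 8 (the proposed annulation).** The carboxylate addition is uphill and reversible, and 18 can eliminate again. The enantiomeric excess will erode if ring closure is slower than catalyst-mediated retro-addition. Doebner-type condensation of 17 with the iminium ion is a possible side reaction. Fallback with known chemistry, C–C instead of C–O: it sets out from ynal 14 and skips 16. A diarylprolinol-catalysed cross-aldol of acetaldehyde onto the ynal (the catalyst enantiomer that gives the 3S aldol; NMP, 4 °C) gives (3S,7R,9S,11R)-3,7,9,11-tetrahydroxy-13-phenyltridec-4-ynal F8. Without purification, Z-selective Ando olefination (ethyl (diphenoxyphosphoryl)acetate, NaI, DBU, THF, −78 → 0 °C) gives ethyl (2Z,5S,9R,11S,13R)-5,9,11,13-tetrahydroxy-15-phenylpentadec-2-en-6-ynoate F9. Catalytic p-TsOH (CH2Cl2, rt) lactonises F9, and the route is rejoined at 19.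

**Step 2 (relay coupling ending on epichlorohydrin).** Risks are a second dithiane addition to the new epoxide, incomplete Brook transfer, and direct displacement of chloride, which would erode the configuration at C4′. Fallback: it sets out from alkyne 9 and bought (R)-epichlorohydrin (ClC[C@H]1CO1). Alkynylation (n-BuLi, BF3·OEt2, THF, −78 °C) gives (2R)-1-chloro-6,6-diethoxyhex-4-yn-2-ol F1, and NaOH (Et2O/H2O) closes it to (2R)-2-(4,4-diethoxybut-2-yn-1-yl)oxirane F2. The relay coupling is then run with lithiated 3, epoxide 2 and, after HMPA, F2 as the stable terminating electrophile. This replaces steps 2 and 3 and comes back to the route at 10.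

**Step 6 (acid unmasking to the unprotected ynal).** Risks are incomplete acetal hydrolysis and hydration or oligomerisation of ynal 14 in acid. Fallback that avoids the ynal and the Wittig step: it sets out from epoxide 8. Bought (E)-pent-2-en-4-yn-1-ol is silylated (TBSCl, imidazole) to tert-butyl(dimethyl){[(2E)-pent-2-en-4-yn-1-yl]oxy}silane F3. Its lithium acetylide opens 8 (BF3·OEt2, −78 °C) to (2R,6E)-8-{[tert-butyl(dimethyl)silyl]oxy}-1-{2-[(2R)-2-{[tert-butyl(dimethyl)silyl]oxy}-4-phenylbutyl]-1,3-dithian-2-yl}oct-6-en-4-yn-2-ol F4. MeI/CaCO3 gives (2E,7R,11R)-1,11-bis{[tert-butyl(dimethyl)silyl]oxy}-7-hydroxy-13-phenyltridec-2-en-4-yn-9-one F5. Et2BOMe/NaBH4 gives (2E,7R,9R,11R)-1,11-bis{[tert-butyl(dimethyl)silyl]oxy}-13-phenyltridec-2-en-4-yne-7,9-diol F6. TBAF gives (2E,7R,9S,11R)-13-phenyltridec-2-en-4-yne-1,7,9,11-tetrol F7. MnO2 (CH2Cl2) oxidises only the primary allylic alcohol of F7, and the route is rejoined at 16.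

## Further compounds

F1 | step 2 | (2R)-1-chloro-6,6-diethoxyhex-4-yn-2-ol | ClC[C@H](O)CC#CC(OCC)OCC
F2 | step 2 | (2R)-2-(4,4-diethoxybut-2-yn-1-yl)oxirane | C1O[C@@H]1CC#CC(OCC)OCC
F3 | step 6 | tert-butyl(dimethyl){[(2E)-pent-2-en-4-yn-1-yl]oxy}silane | C#C/C=C/CO[Si](C)(C)C(C)(C)C
F4 | step 6 | (2R,6E)-8-{[tert-butyl(dimethyl)silyl]oxy}-1-{2-[(2R)-2-{[tert-butyl(dimethyl)silyl]oxy}-4-phenylbutyl]-1,3-dithian-2-yl}oct-6-en-4-yn-2-ol | CC(C)(C)[Si](C)(C)OC/C=C/C#CC[C@@H](O)CC1(SCCCS1)C[C@H](O[Si](C)(C)C(C)(C)C)CCc1ccccc1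
F5 | step 6 | (2E,7R,11R)-1,11-bis{[tert-butyl(dimethyl)silyl]oxy}-7-hydroxy-13-phenyltridec-2-en-4-yn-9-one | CC(C)(C)[Si](C)(C)OC/C=C/C#CC[C@@H](O)CC(=O)C[C@H](O[Si](C)(C)C(C)(C)C)CCc1ccccc1
F6 | step 6 | (2E,7R,9R,11R)-1,11-bis{[tert-butyl(dimethyl)silyl]oxy}-13-phenyltridec-2-en-4-yne-7,9-diol | CC(C)(C)[Si](C)(C)OC/C=C/C#CC[C@@H](O)C[C@@H](O)C[C@H](O[Si](C)(C)C(C)(C)C)CCc1ccccc1
F7 | step 6 | (2E,7R,9S,11R)-13-phenyltridec-2-en-4-yne-1,7,9,11-tetrol | OC/C=C/C#CC[C@@H](O)C[C@@H](O)C[C@H](O)CCc1ccccc1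
F8 | step 8 | (3S,7R,9S,11R)-3,7,9,11-tetrahydroxy-13-phenyltridec-4-ynal | O=CC[C@H](O)C#CC[C@@H](O)C[C@@H](O)C[C@H](O)CCc1ccccc1
F9 | step 8 | ethyl (2Z,5S,9R,11S,13R)-5,9,11,13-tetrahydroxy-15-phenylpentadec-2-en-6-ynoate | CCOC(=O)/C=C\C[C@H](O)C#CC[C@@H](O)C[C@@H](O)C[C@H](O)CCc1ccccc1
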